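The runs were computed on assumed constants, and the scatter is random.

Time is what to watch when this reaction is repeated, starting with the first reading: up to it the maple run averages 0.171 M min⁻¹, slower than it goes afterwards. These are the flasks, the readings and the questions.

| setting | maple | ash | cedar | alder | elm |
|---|---|---|---|---|---|
| J | 1.00 M | 0.600 M | 3.00 M | 1.00 M | 1.00 M |
| Z | 1.20 M | 0.800 M | 1.20 M | 1.20 M | 0.400 M |
| L | 0.0200 M | 0.0200 M | 0.0200 M | 0.0100 M | 0.0200 M |
| time |  |  |  |  | 3.6 min |

- maple run (time / min: [Q] / M): 0.14: 0.024; 0.27: 0.078; 0.52: 0.195; 0.99: 0.364; 1.9: 0.619; 3.6: 0.883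
- ash run (time / min: [Q] / M): 0.14: 0.020; 0.27: 0.038; 0.52: 0.110; 0.99: 0.234; 1.9: 0.396; 3.6: 0.544
- cedar run (time / min: [Q] / M): 0.14: 0.021; 0.27: 0.082; 0.52: 0.237; 0.99: 0.534; 1.9: 0.923; 3.6: 1.169
- alder run (time / min: [Q] / M): 0.14: 0.008; 0.27: 0.037; 0.52: 0.091; 0.99: 0.193; 1.9: 0.366; 3.6: 0.606

(standard deviation of a reading: 0.005 M)

- the power of [Z] that the first rate follows, about the charge of the maple run; measure it at two percent of J made into Q
- the power of [J] that the first rate follows, about the charge of the maple run; measure it at two percent of J made into Q (one fixed amount of Q, the same in the runs compared)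
- the ash run starts with 0.400 M less of J and of Z than the maple run, and with no Q. Compared where both hold the same amount of J, once fifteen percent of what the ash run was charged with has turned into Q, is the ash run faster, slower or alike (within a tenth)?
- Q in the elm run at 3.6 min, as a share of the J charged

- Overall: J + Z -> Q, with L as catalyst.
- Constant volume, constant temperature.
- Bound and free are read together.
- "The second partner" is Z.
- An order is taken over about fifteen percent of the charge, up and down.

Between 0.27 min and 0.52 min the maple run makes Q at a running rate of 0.468 M min⁻¹. Carried back along that straight line, Q reaches zero at 0.103 min. This intercept, the time lost before Q runs at its running rate, is our start-up time τ, the induction period. The same reckoning on the alder run, which holds half the L, gives a running rate of 0.216 M min⁻¹, about half of maple's. Its intercept is 0.0987 min, much like maple's. So between these two runs the running rate follows L, while τ stays put.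

Now the asked point of two percent, 0.0200 M of Q. The maple run holds 0.024 M at 0.14 min, not far past τ, so the first rate is read at the end of the start-up, and we commit to no order from the running rates.

For the elm run, Z is the limiting reagent, so Q stops at 40.0% of the J charged. How near it comes by 3.6 min we take from the cedar run, where J stands in excess. Reckoning cZ as charge minus Q, bound and free together, it falls from 0.277 M to 0.0310 M between 1.9 min and 3.6 min. That reads as a pseudo-first-order constant of 1.29 min⁻¹. We bet that elm decays likewise once τ has passed, though its J is lower. On that bet Z stands at 0.00442 M at 3.6 min, less than the scatter, so our number is 39.6%.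

The forecast gives 0.29 for Z, 0.53 for J, alike, and 39%, lower than our elm share. On the orders it says “I read orders from the rate after it”.

The flask gives 0.16 for Z, 0.52 for J, alike, and 39.9%.

    Ja + J → LJ (57.72 L mol⁻¹ min⁻¹)
    LJ + Z → Q + Ja (246.0 L mol⁻¹ min⁻¹)
    J + Z ⇌ JZ, settled at all times (1.580 L mol⁻¹)
    L + Z → Ja + Z (14.40 L mol⁻¹ min⁻¹)

The two part on the order in Z. Without the association of J and Z to JZ the order in Z comes to 0.46, so that association pulls it down to 0.16. The start-up time then carries over: to reach 0.250 M of Q, τ plus that amount over the running rate gives 0.637 min in the maple run against the flask's 0.688 min, and 1.26 min in the alder run against the flask's 1.27 min.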